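**Retrosynthetic overview** (benzofuran numbering)
- The target is cut back to an open-chain epoxy tetraketide. Ring A is cut at C4–C5, a Claisen closure of a 3,5,7-triketo ester in the way chalcone synthase folds its chain. The dihydrofuran is cut at O1–C2, a 5-exo opening of a (2R)-oxirane with inversion to 2S. Both closures run in one flask.
- The tetraketide comes from the terminal carbanion of an epoxy 3,5-diketo ester and silyl-protected methyl 4-coumarate (bond C5–C=O). Ring B is bought.
- The epoxy diketo ester comes from the 2,4-dianion of methyl 3,5-dioxohexanoate (made from dehydroacetic acid) and an epoxy tosylate (bond C3–C3a).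
- The epoxy tosylate comes from prenol by Sharpless epoxidation. The only stereocentre is set here.
- Ring order: oxirane first, then dihydrofuran and ring A together in the last step. The pyranone of dehydroacetic acid is only a cheap store of the C6 chain and is opened early.

Assumption: the stereocentre of the given SMILES is read as (2S). The epoxy diketo ester and the tetraketide are carried as mixtures of epimers and keto–enol tautomers at the carbon that becomes sp2 in the last step.

Step 1
Reactants: 1 3-methylbut-2-en-1-ol (prenol)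
Product: 3 [(2R)-3,3-dimethyloxiran-2-yl]methyl 4-methylbenzenesulfonate, via (2R)-epoxy alcohol 2 (not isolated)
Conditions: Ti(OiPr)4 (5 mol%), D-(−)-diisopropyl tartrate (7 mol%), t-BuOOH (1.5 equiv, decane), 4 Å MS, CH2Cl2, −20 °C; P(OMe)3 (0.5 equiv), −20 °C; Et3N, DMAP (cat.), TsCl, −10 to 0 °C
Reagents that add atoms: tert-butyl hydroperoxide CC(C)(C)OO; 4-methylbenzenesulfonyl chloride Cc1ccc(cc1)S(=O)(=O)Cl
Why: Katsuki–Sharpless asymmetric epoxidation of a primary allylic alcohol, in which the D-(−)-tartrate/Ti(OiPr)4 complex gives the (2R)-epoxy alcohol (the sense that turns geraniol into its 2R,3R-epoxide), and sulfonylation in the same flask avoids isolating the volatile, water-soluble 2.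

Step 2
Reactants: 4 dehydroacetic acid (3-acetyl-4-hydroxy-6-methyl-2H-pyran-2-one)
Product: 5 methyl 3,5-dioxohexanoate
Conditions: Mg(OMe)2 (2 equiv), MeOH, reflux, 6 h; cold 2 M HCl
Reagents that add atoms: methanol CO; Mg(OMe)2 C[O-].C[O-].[Mg+2]
Why: Methoxide-induced retro-Claisen deacetylation plus lactone methanolysis of a 3-acyl-4-hydroxy-2-pyranone, driven by the stable magnesium chelate of the 3,5-diketo ester, with no stereocentre involved.

Step 3
Reactants: 5 methyl 3,5-dioxohexanoate; 3 [(2R)-3,3-dimethyloxiran-2-yl]methyl 4-methylbenzenesulfonate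
Product: 6 methyl 2-{[(2R)-3,3-dimethyloxiran-2-yl]methyl}-3,5-dioxohexanoate
Conditions: LiN(iPr)2 (2.1 equiv), THF, −78 to 0 °C; 3 (0.9 equiv), DMPU, Bu4NI (10 mol%), 0 to 10 °C; AcOH (1.1 equiv), −20 °C
Reagents that add atoms: none
Why: Hauser–Harris polyanion alkylation, in which the last-formed and least stabilised site of the 2,4-dianion (C2, the β-keto ester carbon) displaces the primary tosylate by SN2, so the oxirane stereocentre is untouched and the new C2 centre is irrelevant because it becomes sp2 in step 5.

Step 4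
Reactants: 7 methyl (E)-3-(4-hydroxyphenyl)prop-2-enoate
Product: 8 methyl (E)-3-{4-[tert-butyl(dimethyl)silyl]oxyphenyl}prop-2-enoate
Conditions: TBSCl (1.1 equiv), imidazole (2.2 equiv), DMF, rt
Reagents that add atoms: tert-butyl(chloro)dimethylsilane CC(C)(C)[Si](C)(C)Cl
Why: Imidazole-promoted silylation of a phenol removes the acidic proton that would quench the polyanion in step 5 and keeps the ester electrophilic, with no stereocentre involved.

Step 5
Reactants: 6 methyl 2-{[(2R)-3,3-dimethyloxiran-2-yl]methyl}-3,5-dioxohexanoate; 8 methyl (E)-3-{4-[tert-butyl(dimethyl)silyl]oxyphenyl}prop-2-enoate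
Product: 12 (E)-1-[(2S)-4,6-dihydroxy-2-(2-hydroxypropan-2-yl)-2,3-dihydro-1-benzofuran-5-yl]-3-(4-hydroxyphenyl)prop-2-en-1-one (target), via epoxy tetraketide 9 (not isolated), via dihydrofuran keto ester 10 (not isolated), via O-silyl chalcone 11 (not isolated)
Conditions: LiN(iPr)2 (4.2 equiv), THF, −78 to −30 °C, 1 h; 8 (1.0 equiv), −78 to −10 °C, 2 h; MeOH (excess), 55 °C, 3 h; poured into ice-cold 1 M HCl (pH 2–3)
Reagents that add atoms: none
Why: Proposed new method: the 2,4,6-trianion of 6 (the fourth equivalent of base takes up the acidic proton of the new 1,3-diketone) is acylated at its terminal, most basic carbon by the non-enolisable ester 8 (Hauser–Harris polyanion acylation) to give 9; after partial protonation by MeOH the 3-oxido oxygen of the β-keto ester enolate opens the tethered oxirane 5-exo-tet at its secondary carbon with inversion, (2R)-oxirane to (2S)-dihydrofuran 10, which sets the stereocentre, fixes the ring oxygen para to the future acyl group and makes C2 a fully substituted sp2 carbon, so the aldol (resorcylate) folding is shut off and only the chalcone-synthase-type Claisen closure C6 to C1 remains, with loss of methoxide and irreversible aromatisation to ring A (11); LiOMe/MeOH then cleaves the aryl silyl ether and the cold acid quench releases the open chalcone instead of the flavanone; the closest known reaction types are the biomimetic Claisen cyclisation of 3,5,7-triketo esters to acylphloroglucinols and the base-induced 5-exo cyclisation of 2-(2,3-epoxy-3-methylbutyl) phenols and 1,3-dicarbonyl compounds to 2-(2-hydroxypropan-2-yl)dihydrofurans.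

**Compound list**
1 | 3-methylbut-2-en-1-ol (prenol) | CC(C)=CCO | starting material
2 | [(2R)-3,3-dimethyloxiran-2-yl]methanol | CC1(C)O[C@@H]1CO | intermediate
3 | [(2R)-3,3-dimethyloxiran-2-yl]methyl 4-methylbenzenesulfonate | CC1(C)O[C@@H]1COS(=O)(=O)c1ccc(C)cc1 | intermediate
4 | dehydroacetic acid (3-acetyl-4-hydroxy-6-methyl-2H-pyran-2-one) | CC(=O)C1=C(O)C=C(C)OC1=O | starting material
5 | methyl 3,5-dioxohexanoate | CC(=O)CC(=O)CC(=O)OC | intermediate
6 | methyl 2-{[(2R)-3,3-dimethyloxiran-2-yl]methyl}-3,5-dioxohexanoate (C2 epimers) | CC(=O)CC(=O)C(C[C@H]1OC1(C)C)C(=O)OC | intermediate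
7 | methyl (E)-3-(4-hydroxyphenyl)prop-2-enoate | COC(=O)/C=C/c1ccc(O)cc1 | starting material
8 | methyl (E)-3-{4-[tert-butyl(dimethyl)silyl]oxyphenyl}prop-2-enoate | COC(=O)/C=C/c1ccc(O[Si](C)(C)C(C)(C)C)cc1 | intermediate
9 | methyl (E)-9-{4-[tert-butyl(dimethyl)silyl]oxyphenyl}-2-{[(2R)-3,3-dimethyloxiran-2-yl]methyl}-3,5,7-trioxonon-8-enoate (C2 epimers) | COC(=O)C(C[C@H]1OC1(C)C)C(=O)CC(=O)CC(=O)/C=C/c1ccc(O[Si](C)(C)C(C)(C)C)cc1 | intermediate
10 | methyl (5S)-2-[(E)-6-{4-[tert-butyl(dimethyl)silyl]oxyphenyl}-2,4-dioxohex-5-enyl]-5-(2-hydroxypropan-2-yl)-4,5-dihydrofuran-3-carboxylate | COC(=O)C1=C(CC(=O)CC(=O)/C=C/c2ccc(O[Si](C)(C)C(C)(C)C)cc2)O[C@@H](C1)C(C)(C)O | intermediate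
11 | (E)-3-{4-[tert-butyl(dimethyl)silyl]oxyphenyl}-1-[(2S)-4,6-dihydroxy-2-(2-hydroxypropan-2-yl)-2,3-dihydro-1-benzofuran-5-yl]prop-2-en-1-one | CC(C)(O)[C@@H]1Cc2c(cc(O)c(C(=O)/C=C/c3ccc(O[Si](C)(C)C(C)(C)C)cc3)c2O)O1 | intermediate
12 | (E)-1-[(2S)-4,6-dihydroxy-2-(2-hydroxypropan-2-yl)-2,3-dihydro-1-benzofuran-5-yl]-3-(4-hydroxyphenyl)prop-2-en-1-one | CC(C)(O)[C@@H]1Cc2c(cc(O)c(C(=O)/C=C/c3ccc(O)cc3)c2O)O1 | target

Total step count: 5. Longest linear sequence: 3 (1 → 3 → 6 → 12, or 4 → 5 → 6 → 12).

**Steps most likely to fail**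

Step 5 carries the most risk. The carbanion may add to 8 in conjugate fashion instead of at the ester. Under polyanion conditions carbon rather than oxygen may attack the oxirane. The Claisen closure onto the vinylogous carbonate ester of 10 may be slow. The chalcone may drift to the flavanone on work-up, so 12 is kept acidic and cold and is chromatographed quickly. The fallback runs from 6 back to 11 and closes the rings one after the other through a pyranone. DBU in toluene at 60 °C turns 6 into (2S)-2-(2-hydroxypropan-2-yl)-6-methyl-2,3-dihydro-4H-furo[3,2-c]pyran-4-one F1 by oxirane opening and enol lactonisation. Lateral lithiation of its 6-methyl group with LiN(iPr)2 (3.2 equiv) and acylation with 8 gives (2S)-6-[(E)-4-{4-[tert-butyl(dimethyl)silyl]oxyphenyl}-2-oxobut-3-enyl]-2-(2-hydroxypropan-2-yl)-2,3-dihydro-4H-furo[3,2-c]pyran-4-one F2. Mg(OMe)2 in refluxing MeOH then carries out the classical ring transformation of a 6-(2-oxoalkyl)-2-pyranone into an acylphloroglucinol. This delivers 11, which loses its silyl group in the same medium to give 12.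

Step 3 may give C4- or O-alkylation, or may cyclise too early. The fallback runs from 3 back to 6 and grows the chain outward from an unambiguous monoanion. The sodium enolate of methyl acetoacetate (NaH, THF/DMF, rt) is alkylated with 3 to give methyl 2-acetyl-3-[(2R)-3,3-dimethyloxiran-2-yl]propanoate F3. Its dianion (LiN(iPr)2, 2.1 equiv, −78 °C) is acetylated at the terminal carbon with N-methoxy-N-methylacetamide to give 6.

Step 1 may give only about 90–95% ee, and the volatile, acid-sensitive epoxide is easily lost. In any case 12 is recrystallised to constant ee. The fallback runs from 1 back to 2 and replaces the titanium–tartrate control by an organocatalytic dioxirane epoxidation. Ac2O/pyridine gives 3-methylbut-2-enyl acetate F4. The D-fructose-derived ketone catalyst (1,2:4,5-di-O-isopropylidene-β-D-erythro-2,3-hexodiulo-2,6-pyranose, 30 mol%) is used with KHSO5 and K2CO3 in MeCN/dimethoxymethane/water at 0 °C and gives [(2R)-3,3-dimethyloxiran-2-yl]methyl acetate F5. K2CO3 in MeOH releases 2, which is tosylated to 3 as in the second half of step 1.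

**Further compounds**
F1 | step 5 | (2S)-2-(2-hydroxypropan-2-yl)-6-methyl-2,3-dihydro-4H-furo[3,2-c]pyran-4-one | CC1=CC2=C(C[C@H](O2)C(C)(C)O)C(=O)O1
F2 | step 5 | (2S)-6-[(E)-4-{4-[tert-butyl(dimethyl)silyl]oxyphenyl}-2-oxobut-3-enyl]-2-(2-hydroxypropan-2-yl)-2,3-dihydro-4H-furo[3,2-c]pyran-4-one | CC(C)(O)[C@@H]1CC2=C(O1)C=C(CC(=O)/C=C/c1ccc(O[Si](C)(C)C(C)(C)C)cc1)OC2=O
F3 | step 3 | methyl 2-acetyl-3-[(2R)-3,3-dimethyloxiran-2-yl]propanoate | CC(=O)C(C[C@H]1OC1(C)C)C(=O)OC
F4 | step 1 | 3-methylbut-2-enyl acetate | CC(C)=CCOC(C)=O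
F5 | step 1 | [(2R)-3,3-dimethyloxiran-2-yl]methyl acetate | CC(=O)OC[C@H]1OC1(C)C
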